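**Strategy**

The plan disconnects the C8–C9 bond shared by rings B and C (gibberellane numbering). C9 is β to the C12 ketone, and C8 becomes the α-carbon of an aldehyde once ring C is opened at C13–C14, so the 1,5-relationship C12/C14 is the handle. The precursor is a monocyclic ring A 19,20-lactone carrying an (E)-butenone on C10 and an α-propargyl aldehyde chain on C5. One amine-catalysed Michael–aldol cascade closes ring B through C8–C9, sets the quaternary C8 and C9, and closes ring C. A temporary cyclopentanone (C19–C7 bond), made by a proline aldol, fixes C4, C5, C6 and C10 beforehand; a gold-catalysed Conia-ene reaction adds ring D.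

Key step: step 13

Remark on numbering: gibberellane numbering is used for every intermediate (C1–C3 ring A methylenes; C4 with C18 methyl and C19 carboxyl; C5; C6 with C7 carboxyl; C8; C9; C10 with C20; C11; C12 ketone; C13; C14; C15; C16=C17).

Remark: the sense of induction of the proline aldol in step 4 is to be established on the first run; the proline enantiomer that leads to the (7aR) enal 7 is meant.

**Route**

Step 1
Reactants: 1 2-methylcyclopentane-1,3-dione; 2 acrolein
Product: 3 3-(1-methyl-2,5-dioxocyclopentyl)propanal
Conditions: H2O, rt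
Reagents that add atoms: none
Why: The acidic 2-position of the 1,3-dione adds to acrolein in a Michael addition that needs no added base in water and creates no stereocenter.

Step 2
Reactants: 3 3-(1-methyl-2,5-dioxocyclopentyl)propanal
Product: 4 (2E)-5-(1-methyl-2,5-dioxocyclopentyl)pent-2-enal
Conditions: Ph3P=CHCHO, toluene, 80 °C
Reagents that add atoms: (triphenylphosphoranylidene)acetaldehyde, O=CC=P(c1ccccc1)(c1ccccc1)c1ccccc1
Why: Wittig olefination with this stabilised ylide is selective for the aldehyde over the two ring ketones and should give the (E)-enal.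

Step 3
Reactants: 4 (2E)-5-(1-methyl-2,5-dioxocyclopentyl)pent-2-enal
Product: 5 5-(1-methyl-2,5-dioxocyclopentyl)pentanal
Conditions: H2 (1 atm), Pd/C, EtOAc, rt
Reagents that add atoms: none
Why: Catalytic hydrogenation over palladium saturates the conjugated C=C bond much faster than it touches the aldehyde or the ketones.

Step 4
Reactants: 5 5-(1-methyl-2,5-dioxocyclopentyl)pentanal
Product: 7 (7aR)-7a-methyl-1-oxo-2,3,5,6,7,7a-hexahydro-1H-indene-4-carbaldehyde, via ketol 6 (not isolated)
Conditions: proline (20 mol %, enantiomer giving 7), MeCN, rt; then TsOH·H2O (cat.), toluene, 70 °C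
Reagents that add atoms: none
Why: Proline-catalysed intramolecular aldol reaction of the Hajos–Parrish type (6-enolexo): the aldehyde enamine attacks one of the two enantiotopic ring carbonyls under direction of the catalyst's carboxylic acid, which sets C4, and acid then dehydrates ketol 6 to the conjugated enal.

Step 5
Reactants: 7 (7aR)-7a-methyl-1-oxo-2,3,5,6,7,7a-hexahydro-1H-indene-4-carbaldehyde
Product: 8 trimethylsilyl enol ether of 7 at the ring ketone (C19=C7)
Conditions: LiN(SiMe3)2, Me3SiCl, THF, −78 °C
Reagents that add atoms: chlorotrimethylsilane, C[Si](C)(C)Cl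
Why: Kinetic enolisation of the ketone at C7, its only α-position, with in situ silylation (silyl enol ether formation) masks the C19 ketone so that the next base can only deprotonate the enal; the bulky amide neither adds to the conjugated aldehyde nor removes its γ-protons at a comparable rate.

Step 6
Reactants: 8 trimethylsilyl enol ether of 7
Product: 10 bis-silylated quaternary aldehyde (C10 bearing CHO and CH2OSiMe2t-Bu; diene C5=C6/C7=C19), via lithium alkoxide 9 (not isolated)
Conditions: LiN(i-Pr)2, THF, −78 °C; CH2O (monomer from cracked paraformaldehyde, 1.2 equiv); t-BuMe2SiOTf, 2,6-lutidine, −78 °C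
Reagents that add atoms: formaldehyde, C=O; tert-butyldimethylsilyl trifluoromethanesulfonate, CC(C)(C)[Si](C)(C)OS(=O)(=O)C(F)(F)F
Why: Deprotonation at the doubly allylic C6 gives the extended aldehyde enolate, which adds to formaldehyde at its α-carbon C10 (deconjugative aldol hydroxymethylation) on the face opposite the pseudo-axial angular methyl group, setting the quaternary C10 with C20 trans to C18, and silylation of the alkoxide blocks retro-aldol cleavage.

Step 7
Reactants: 10 bis-silylated quaternary aldehyde
Product: 12 (3aS,4R,7aR)-4-{[(tert-butyldimethylsilyl)oxy]methyl}-7a-methyl-1-oxo-3a,4,5,6,7,7a-hexahydro-1H-indene-4-carbaldehyde, via deconjugated ketone 11 (not isolated)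
Conditions: citric acid, THF/H2O, 0 °C; then DBU (cat.), CH2Cl2, rt
Reagents that add atoms: none
Why: Mild acid hydrolyses the silyl dienol ether and the amidine base moves the double bond into conjugation with the C19 ketone (β,γ to α,β isomerisation), the new C5 centre being set under thermodynamic control as the cis-fused hydrindenone with H5 cis to the angular methyl group, as known for 14β-15-en-17-one steroids.

Step 8
Reactants: 12 cis-fused enone aldehyde
Product: 13 (3aS,4R,7aR)-4-{[(tert-butyldimethylsilyl)oxy]methyl}-7a-methyl-4-[(1E)-3-oxobut-1-en-1-yl]-3a,4,5,6,7,7a-hexahydro-1H-inden-1-one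
Conditions: Ph3P=CHC(O)CH3, toluene, 100 °C
Reagents that add atoms: 1-(triphenylphosphoranylidene)propan-2-one, CC(=O)C=P(c1ccccc1)(c1ccccc1)c1ccccc1
Why: Wittig olefination of the neopentyl aldehyde with the acetonyl ylide gives the (E)-enone, and neither the cyclopentenone carbonyl nor the silyl ether reacts with this stabilised ylide.

Step 9
Reactants: 14 pent-4-ynal
Product: 15 tert-butyldimethyl(penta-1-en-4-yn-1-yloxy)silane (E/Z mixture)
Conditions: t-BuMe2SiOTf, Et3N, CH2Cl2, 0 °C
Reagents that add atoms: tert-butyldimethylsilyl trifluoromethanesulfonate, CC(C)(C)[Si](C)(C)OS(=O)(=O)C(F)(F)F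
Why: Soft enolisation of the aldehyde with the silyl triflate and triethylamine gives the enol silane (silyl enol ether formation), whose double-bond geometry is irrelevant because C8 is planarised again in step 13.

Step 10
Reactants: 13 bis-enone; 15 enol silane
Product: 16 silyl enol ether (C19=C7) carrying at C6 the 1-formylbut-3-yn-1-yl group cis to H5 and the angular methyl (C8 epimers)
Conditions: t-BuMe2SiOTf (10 mol %), CH2Cl2, −78 °C, enol silane added slowly in equimolar amount; Et3N quench
Reagents that add atoms: none
Why: Mukaiyama–Michael addition: the enol silane attacks the cyclopentenone β-carbon C6 on the convex face, anti to the C5–C10 bond, which sets C6, while the acyclic enone is shielded at its β-carbon by the quaternary C10; the silyl group passes from the enol oxygen of 15 to the C19 oxygen, so 16 is the adduct of one molecule of each reactant and holds every atom of both, and equimolar use of 15 keeps the new aldehyde from a following Mukaiyama aldol reaction.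

Step 11
Reactants: 16 silyl enol ether
Product: 18 ring A seco acid (C19 CO2H, C7 CO2Me, C20 silyl ether, C14 aldehyde; C8 epimers), via methoxy hydroperoxide 17 (not isolated)
Conditions: O3, NaHCO3, CH2Cl2/MeOH, −78 °C; Ac2O, Et3N, 0 °C to rt; aqueous work-up at pH 4
Reagents that add atoms: ozone, [O-][O+]=O; methanol, CO
Why: Ozonolysis of the electron-rich silyl enol ether, much faster than attack on the alkyne or the enone, gives the C19 silyl ester and the C7 carbonyl oxide, which methanol traps and acetic anhydride with triethylamine dehydrates to the methyl ester, so the temporary ring becomes the two differentiated carboxyl groups without touching C4, C5 or C6.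

Step 12
Reactants: 18 ring A seco acid
Product: 20 19,20-lactone aldehyde (C8 epimers), via hydroxy acid 19 (not isolated)
Conditions: HF·pyridine, THF, 0 °C to rt
Reagents that add atoms: none
Why: Fluoride removes the primary silyl ether and the freed C20 hydroxyl lactonises onto the cis-1,3-diaxial C19 acid (acid-promoted δ-lactonisation), which masks C19 and C20 together and locks ring A in the chair with C6 and C9 equatorial.

Step 13
Reactants: 20 19,20-lactone aldehyde
Product: 23 tetracyclic enone lactone (rings A, B and C; C12 ketone, C13=C14; C8 propargyl; C7 methyl ester), via keto aldehyde 21 (not isolated), via aldol 22 (not isolated)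
Conditions: pyrrolidine (30 mol %), AcOH (30 mol %), toluene, 25 to 60 °C
Reagents that add atoms: none
Why: Pyrrolidine converts the C14 aldehyde into an enamine whose nucleophilic C8 adds to C9 of the (E)-enone, and after hydrolysis the C12 methyl ketone condenses through C13 with the C14 aldehyde and loses water (intramolecular Michael addition followed by aldol condensation, a Robinson annulation run within one molecule). Ring B closes in a 5-exo-trig mode through C8–C9, and ring C closes in a 6-(enolendo)-exo-trig aldol mode through C13–C14. C9 is set by the substrate: the lactone holds ring A in one chair, and in the low-energy rotamer about C10–C9 the C10–C20 bond eclipses the alkene, so the face turned towards C6 gives C11 cis and H9 trans to C20. The quaternary C8 is set by the compact synclinal enamine–enone transition state, in which allylic strain keeps H6 in the enamine plane; this places C14 cis to C11 and the propargyl group on the opposite face, the only arrangement from which ring C can close. The step needs attack at C9 rather than reaction at C20 or C12, which is secured by C20 being tied up in the lactone and by the aldehyde being the only carbonyl that forms an enamine readily; both C8 epimers of 20 converge because C8 is planar in the enamine.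

Step 14
Reactants: 23 tetracyclic enone lactone
Product: 24 C12 tert-butyldimethylsilyl enol ether (C12=C13)
Conditions: LiBH(s-Bu)3, THF, −78 °C; then t-BuMe2SiOTf, Et3N, −78 to 0 °C
Reagents that add atoms: tert-butyldimethylsilyl trifluoromethanesulfonate, CC(C)(C)[Si](C)(C)OS(=O)(=O)C(F)(F)F
Why: The hindered borohydride reduces the β-unsubstituted cyclohexenone in the 1,4-sense and the resulting enolate is silylated on oxygen (conjugate reduction with enolate trapping), which fixes the enol ether regiochemistry at C12–C13 while the lactone, ester and alkyne survive at low temperature.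

Step 15
Reactants: 24 C12 silyl enol ether
Product: 25 methyl ester 19,20-lactone with the complete ring system (C12 ketone, C16 methylene)
Conditions: (Ph3P)AuCl (5 mol %), AgBF4 (5 mol %), CH2Cl2/MeOH (10:1), rt
Reagents that add atoms: none
Why: Cationic monovalent gold activates the alkyne for 5-exo-dig attack by the silyl enol ether carbon C13 (Conia-ene type carbocyclisation) and protodeauration gives the exocyclic methylene; the one-carbon bridge can form only on the face of ring C that bears the C15 chain, which sets C13.

Step 16
Reactants: 25 methyl ester 19,20-lactone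
Product: 27 diallyl 20-hydroxy diester, via dipotassium salt 26 (not isolated)
Conditions: KOH (2 equiv), dioxane/H2O, 80 °C; evaporate; allyl bromide, DMF, rt
Reagents that add atoms: potassium hydroxide, [K+].[OH-]; allyl bromide, C=CCBr
Why: Hydroxide opens the δ-lactone and saponifies the C7 methyl ester, and alkylation of the dicarboxylate with allyl bromide in DMF (carboxylate SN2 esterification) gives the diallyl ester with the C20 alcohol free, while the carboxylate form prevents relactonisation and epimerisation at C6.

Step 17
Reactants: 27 diallyl 20-hydroxy diester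
Product: 28 diallyl ester of the target (C20 aldehyde)
Conditions: Dess–Martin periodinane, NaHCO3, CH2Cl2, 0 °C
Reagents that add atoms: none
Why: Dess–Martin oxidation under buffered neutral conditions turns the neopentyl primary alcohol into the C20 aldehyde faster than it can relactonise onto the allyl ester.

Step 18
Reactants: 28 diallyl ester of the target
Product: 29 target diacid CNP0412196.1
Conditions: Pd(PPh3)4 (5 mol %), morpholine, THF, rt; work-up at pH 3
Reagents that add atoms: none
Why: Zerovalent palladium ionises both allyl esters to π-allyl complexes that morpholine captures (Tsuji–Trost deallylation), which frees the two acids without touching the aldehyde, the ketone or the exocyclic alkene.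

**Compound list**

1 | 2-methylcyclopentane-1,3-dione | CC1C(=O)CCC1=O | starting material
2 | acrolein (prop-2-enal) | C=CC=O | starting material
3 | 3-(1-methyl-2,5-dioxocyclopentyl)propanal | CC1(CCC=O)C(=O)CCC1=O | intermediate
4 | (2E)-5-(1-methyl-2,5-dioxocyclopentyl)pent-2-enal | CC1(CC/C=C/C=O)C(=O)CCC1=O | intermediate
5 | 5-(1-methyl-2,5-dioxocyclopentyl)pentanal | CC1(CCCCC=O)C(=O)CCC1=O | intermediate
6 | (3aR,7aR)-3a-hydroxy-7a-methyl-1-oxooctahydro-1H-indene-4-carbaldehyde (cis-fused ketol, configuration at the formyl-bearing carbon not defined) | O=CC1CCC[C@@]2(C)C(=O)CC[C@@]12O | intermediate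
7 | (7aR)-7a-methyl-1-oxo-2,3,5,6,7,7a-hexahydro-1H-indene-4-carbaldehyde | O=CC1=C2CCC(=O)[C@]2(C)CCC1 | intermediate
8 | (7aR) trimethylsilyl enol ether of 7 (enol ether C19=C7, enal C5=C10) | O=CC1=C2CC=C(O[Si](C)(C)C)[C@]2(C)CCC1 | intermediate
9 | (4R,7aR) hydroxymethyl aldol adduct, formed as its lithium alkoxide (drawn as the alcohol) | O=C[C@]1(CO)CCC[C@@]2(C)C(O[Si](C)(C)C)=CC=C12 | intermediate
10 | (4R,7aR)-4-{[(tert-butyldimethylsilyl)oxy]methyl}-7a-methyl-1-[(trimethylsilyl)oxy] diene aldehyde (diene C5=C6/C7=C19; C20 anti to the angular methyl) | O=C[C@]1(CO[Si](C)(C)C(C)(C)C)CCC[C@@]2(C)C(O[Si](C)(C)C)=CC=C12 | intermediate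
11 | (4R,7aR)-4-{[(tert-butyldimethylsilyl)oxy]methyl}-7a-methyl-1-oxo-2,4,5,6,7,7a-hexahydro-1H-indene-4-carbaldehyde (β,γ-unsaturated ketone, C5=C6) | O=C[C@]1(CO[Si](C)(C)C(C)(C)C)CCC[C@@]2(C)C(=O)CC=C12 | intermediate
12 | (3aS,4R,7aR)-4-{[(tert-butyldimethylsilyl)oxy]methyl}-7a-methyl-1-oxo-3a,4,5,6,7,7a-hexahydro-1H-indene-4-carbaldehyde (cis-fused) | O=C[C@]1(CO[Si](C)(C)C(C)(C)C)CCC[C@@]2(C)C(=O)C=C[C@@H]12 | intermediate
13 | (3aS,4R,7aR)-4-{[(tert-butyldimethylsilyl)oxy]methyl}-7a-methyl-4-[(1E)-3-oxobut-1-en-1-yl]-3a,4,5,6,7,7a-hexahydro-1H-inden-1-one | CC(=O)/C=C/[C@]1(CO[Si](C)(C)C(C)(C)C)CCC[C@@]2(C)C(=O)C=C[C@@H]12 | intermediate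
14 | pent-4-ynal | C#CCCC=O | starting material
15 | tert-butyldimethyl(penta-1-en-4-yn-1-yloxy)silane (E/Z mixture) | C#CCC=CO[Si](C)(C)C(C)(C)C | intermediate
16 | Mukaiyama–Michael adduct: C19=C7 tert-butyldimethylsilyl enol ether with the 1-formylbut-3-yn-1-yl group on C6, cis to H5 and the angular methyl (C8 epimers) | CC(=O)/C=C/[C@]1(CO[Si](C)(C)C(C)(C)C)CCC[C@@]2(C)C(O[Si](C)(C)C(C)(C)C)=C[C@H](C(C=O)CC#C)[C@@H]12 | intermediate
17 | C19 silyl ester with C7 as methoxy hydroperoxide (C8 epimers) | CC(=O)/C=C/[C@]1(CO[Si](C)(C)C(C)(C)C)CCC[C@@](C)(C(=O)O[Si](C)(C)C(C)(C)C)[C@H]1[C@H](C(OC)OO)C(C=O)CC#C | intermediate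
18 | ring A seco acid: C4 (methyl, CO2H), C10 (CH2OSiMe2t-Bu, (E)-3-oxobutenyl), C6 (CO2Me), C8 (CHO, propargyl; epimers); C4, C5, C6, C10 as in the target | CC(=O)/C=C/[C@]1(CO[Si](C)(C)C(C)(C)C)CCC[C@@](C)(C(=O)O)[C@H]1[C@H](C(=O)OC)C(C=O)CC#C | intermediate
19 | 20-hydroxy 19-acid (C8 epimers) | CC(=O)/C=C/[C@]1(CO)CCC[C@@](C)(C(=O)O)[C@H]1[C@H](C(=O)OC)C(C=O)CC#C | intermediate
20 | 19,20-lactone aldehyde (3-oxabicyclo[3.3.1]nonan-2-one core; C8 epimers) | CC(=O)/C=C/[C@]12COC(=O)[C@](C)(CCC1)[C@H]2[C@H](C(=O)OC)C(C=O)CC#C | intermediate
21 | Michael adduct: ring B closed, C8 (CHO, propargyl), C9 (2-oxopropyl); C4, C5, C6, C8, C9, C10 as in the target | C#CC[C@]1(C=O)[C@@H](CC(C)=O)[C@]23COC(=O)[C@](C)(CCC2)[C@H]3[C@@H]1C(=O)OC | intermediate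
22 | aldol: ring C closed, C14 hydroxyl (configuration not defined), C12 ketone | C#CC[C@]12C(O)CC(=O)C[C@H]1[C@]13COC(=O)[C@](C)(CCC1)[C@H]3[C@@H]2C(=O)OC | intermediate
23 | tetracyclic enone lactone: C12 ketone, C13=C14, C8 propargyl, C7 methyl ester; C4, C5, C6, C8, C9, C10 as in the target | C#CC[C@]12C=CC(=O)C[C@H]1[C@]13COC(=O)[C@](C)(CCC1)[C@H]3[C@@H]2C(=O)OC | intermediate
24 | C12 tert-butyldimethylsilyl enol ether (C12=C13) of the reduced ketone | C#CC[C@]12CC=C(O[Si](C)(C)C(C)(C)C)C[C@H]1[C@]13COC(=O)[C@](C)(CCC1)[C@H]3[C@@H]2C(=O)OC | intermediate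
25 | methyl ester 19,20-lactone with rings A–D, C12 ketone and C16 methylene; all seven stereocenters as in the target | C=C1C[C@]23C[C@H]1C(=O)C[C@H]2[C@]14COC(=O)[C@](C)(CCC1)[C@H]4[C@@H]3C(=O)OC | intermediate
26 | dipotassium 20-hydroxy-7,19-dicarboxylate | C=C1C[C@]23C[C@H]1C(=O)C[C@H]2[C@]1(CO)CCC[C@@](C)(C(=O)[O-])[C@H]1[C@@H]3C(=O)[O-].[K+].[K+] | intermediate
27 | diallyl 20-hydroxy-12-oxo-7,19-diester | C=C1C[C@]23C[C@H]1C(=O)C[C@H]2[C@]1(CO)CCC[C@@](C)(C(=O)OCC=C)[C@H]1[C@@H]3C(=O)OCC=C | intermediate
28 | diallyl ester of the target (C20 aldehyde) | C=C1C[C@]23C[C@H]1C(=O)C[C@H]2[C@]1(C=O)CCC[C@@](C)(C(=O)OCC=C)[C@H]1[C@@H]3C(=O)OCC=C | intermediate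
29 | CNP0412196.1, (4R,5S,6S,8R,9R,10R,13R) in gibberellane numbering: 20-oxo-12-oxo-16-ene-7,19-dioic acid | C=C1C[C@]23C[C@H]1C(=O)C[C@H]2[C@]1(C=O)CCC[C@@](C)(C(=O)O)[C@H]1[C@@H]3C(=O)O | target

**Totals and risks**

Total step count: 18. Longest linear sequence: 17 steps (steps 1 to 8 and 10 to 18; step 9 prepares enol silane 15).

Steps most likely to fail:

Step 13 (key step). The enamine Michael addition may show poor facial selectivity at C9, or enamine formation from the α-branched aldehyde may be slow enough that intermolecular aldol condensation takes over. The fallback sets out from 20 and replaces the ionic cascade by a pericyclic ring closure. Acetalisation of the aldehyde (HC(OMe)3, pyridinium tosylate, MeOH) should give the dimethyl acetal F1. Me3SiOTf and i-Pr2NEt then eliminate methanol to the methyl enol ether F2; the transient silyl dienol ether of the methyl ketone is cleaved again by K2CO3 in MeOH on work-up. Heating in toluene (140 °C, sealed tube) should bring about an intramolecular oxa-Diels–Alder reaction with inverse electron demand, the enone acting as heterodiene; it forms C8–C9 and O–C14 through a bicyclic transition state that forces C14 and C11 cis and gives the methoxydihydropyran F3. Aqueous HCl in THF unravels F3 to keto aldehyde 21, and pyrrolidinium acetate closes ring C, which returns to the route at 23.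

Step 10. The enol silane may also add to the acyclic enone, or the product aldehyde may undergo aldol oligomerisation with the enol silane. The fallback sets out from 12 and carries the C9 side chain as a poorer acceptor. Wittig reaction with Ph3P=CHC(O)SEt should give the unsaturated thioester F4, which is inert under the silyl-triflate-catalysed conditions. Mukaiyama–Michael addition of 15 then gives the silyl enol ether F5, and ozonolysis with the work-up of step 11 gives the thioester acid F6. Fukuyama coupling (MeZnI, PdCl2(PPh3)2, toluene) converts the thioester into the methyl ketone in the presence of the aldehyde and returns to the route at 18.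

Step 6. Formaldehyde may attack at C6 instead of C10 or syn to the angular methyl group, and the aldolate may lose formaldehyde again before it is silylated. The fallback sets out from 7 without protection of the ketone and uses covalent catalysis in place of the lithium enolate. Proline-catalysed cross-aldol reaction with aqueous formaldehyde in DMSO proceeds through the dienamine of the enal, which forms only at the aldehyde, and should give the hydroxy aldehyde F7 with the same facial preference. Silylation (t-BuMe2SiCl, imidazole, DMF) gives 11, here isolated, and DBU as in step 7 returns to the route at 12.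

Further compounds
F1 | step 13 | dimethyl acetal of lactone aldehyde 20 (C8 epimers) | CC(=O)/C=C/[C@]12COC(=O)[C@](C)(CCC1)[C@H]2[C@H](C(=O)OC)C(C(OC)OC)CC#C
F2 | step 13 | methyl enol ether (C8=C14, E/Z mixture) of lactone aldehyde 20 | CC(=O)/C=C/[C@]12COC(=O)[C@](C)(CCC1)[C@H]2[C@H](C(=O)OC)C(=COC)CC#C
F3 | step 13 | 2-methoxy-3,4-dihydro-2H-pyran cycloadduct (O–C14 and C8–C9 formed; C14 not defined) | C#CC[C@]12C(OC)OC(C)=C[C@H]1[C@]13COC(=O)[C@](C)(CCC1)[C@H]3[C@@H]2C(=O)OC
F4 | step 10 | S-ethyl (2E)-enethioate analogue of 13 | CCSC(=O)/C=C/[C@]1(CO[Si](C)(C)C(C)(C)C)CCC[C@@]2(C)C(=O)C=C[C@@H]12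
F5 | step 10 | Mukaiyama–Michael adduct of F4 (C19=C7 silyl enol ether, C8 epimers) | CCSC(=O)/C=C/[C@]1(CO[Si](C)(C)C(C)(C)C)CCC[C@@]2(C)C(O[Si](C)(C)C(C)(C)C)=C[C@H](C(C=O)CC#C)[C@@H]12
F6 | step 10 | thioester analogue of seco acid 18 | CCSC(=O)/C=C/[C@]1(CO[Si](C)(C)C(C)(C)C)CCC[C@@](C)(C(=O)O)[C@H]1[C@H](C(=O)OC)C(C=O)CC#C
F7 | step 6 | (4R,7aR)-4-(hydroxymethyl)-7a-methyl-1-oxo-2,4,5,6,7,7a-hexahydro-1H-indene-4-carbaldehyde | O=C[C@]1(CO)CCC[C@@]2(C)C(=O)CC=C12
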